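Teal was the run I had to work from, and what I chose to freeze from it was the late loss of L.

- teal: L 1 M; D 3 mol%; run made earlier
- flask: L 0.50 M; D 3 mol%; time 8.0 d

teal run (percent of the L charged)

| time / h | Q / % | L / % |
|---|---|---|
| 2.50 | 1 | 100 |
| 6.00 | 6 | 94 |
| 12.0 | 20 | 81 |
| 20.0 | 32 | 65 |

(standard deviation of a reading: 1.5 percentage points)

1. average number of monomer units in a chain (chains begun, living or dead) at 8.0 d
2. part of the L that has reacted at 8.0 d

- the average divides the monomer in chains by the number of chains begun, living and dead together
- the earlier runs do not show the number of chains; that part of a forecast is a guess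
- no earlier run changes the charge of D; that part of a forecast is a guess

Teal showed L lost as Q formed, after a delay. Its two last readings gave a slope of ln(fraction of L left) of 0.0275 h⁻¹, still higher than the 0.0248 h⁻¹ of the stretch before, so the line was still curving and holding the slope fixed was my assumption; both slopes are readings that carry their scatter. Taking the last slope as a straight line and running it back gave a delay of 4.34 h. I built the flask up in three moves.

Main step alone, with teal's slope unchanged, left this fraction of L at 8.0 d: 0.508%.

The flask's D charge is half of teal's, and I guessed the slope follows it. This plateau slope, the pseudo-first-order loss of L per hour that I assumed to hold after the delay, is then 0.0138 h⁻¹, which leaves 7.13%.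

I guessed the delay grows with the dilution, to twice teal's, or 8.68 h. That leaves 8.03%, so c is 92.0%.

Teal shows no chain count, so I reckoned no dp.

The forecast gave dp 32 (25 to 55), saying “This is a guess, since chain numbers were never measured”, and c 90% (75% to 98%), a c lower than mine.

The flask gave dp 157 and c 90.1%. At 8.00 d, J held 78.4% of the D charged and X held 17.8%. Starting from the 34.0% of L in the flask at 4.00 d, the plateau slope gave 9.04% at 8.00 d, and the flask stood at 9.90%.

    L + D → X + Q (k = 7.28 × 10⁻⁶ M⁻¹ s⁻¹)
    L → Z (k = 1.97 × 10⁻⁷ s⁻¹)
    D → J (k = 1.44 × 10⁻⁵ s⁻¹)
    L + D → E (k = 1.53 × 10⁻⁶ M⁻¹ s⁻¹)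
    L + X → Q + X, rate k5*[X]*[L] (k = 0.00126 M⁻¹ s⁻¹)

The same flask read at 50 h: the plateau slope and my delay gave 56.6% of L left, so c of 43.4%. Computed, it held 61.2% of L, with c 38.8%.

The readings are simulated for an exercise; the scatter is artificial.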